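I had to say how much target Saturday's and Monday's flasks held after 25 h, and whether more than 2 percentage points parted them.

| setting | winter | summer | dusk | Saturday's | Monday's |
|---|---|---|---|---|---|
| starting material | 0.086 M | 0.23 M | 0.20 M | 0.20 M | 0.060 M |
| protic impurity | 0.040 M | 0.040 M | 0.026 M | 0.0400 M | 0.0250 M |
| remark | run made earlier | run made earlier | run made earlier |  |  |
| time |  |  |  | 25 h | 25 h |

| run | time / h | target / % |
|---|---|---|
| winter | 0.667 | 0.1 |
| winter | 2.00 | 0.4 |
| winter | 4.00 | 0.7 |
| winter | 5.00 | 2.6 |
| winter | 8.00 | 4.7 |
| winter | 10.0 | 7.3 |
| winter | 12.0 | 8.8 |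
| summer | 2.00 | 0.7 |
| summer | 4.00 | 0.7 |
| summer | 5.00 | 1.5 |
| summer | 8.00 | 4.8 |
| summer | 10.0 | 7.1 |
| summer | 12.0 | 9.0 |
| dusk | 2.50 | 0.3 |
| dusk | 5.00 | 2.6 |
| dusk | 8.00 | 5.5 |
| dusk | 10.0 | 7.1 |
| dusk | 12.0 | 9.6 |

(standard deviation of a reading: 0.5 percentage points)

1. the winner by amount of target, in percent of the starting material charged; "neither" if no more than 2 percentage points parts them (Saturday's / Monday's / neither)
2. how much target is there at the end, in percent of the starting material charged: Saturday's
3. how much target is there at the end, in percent of the starting material charged: Monday's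

At 12.0 h the earlier runs stood at 8.8%, 9.0% and 9.6%, with a scatter of 0.5 points, although winter and summer differed in starting charge from 0.086 M to 0.23 M. I therefore reckoned in fractions of the charge and took one curve for all the flasks. My first estimate was a straight line through summer's last two readings, which gave 21.4%. But a line holds the rate fixed, and summer gained 4.2 points from 8.00 h to 12.0 h against 0.7% in the first 4.00 h.

So I treated the route through intermediate A as two equal first-order lags in series, which pass the fraction 1 − (1 + x)·exp(−x) of the charge, where x is time over the lag constant. Setting x to 0.5 gave 9.02%, which matched summer's last reading, so the lag constant, the time constant of each lag, was 24.0 h. At 25 h the curve gave 28.0%.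

One objection was the impurity, since Monday's has about dusk's concentration and Saturday's has summer's. Dusk led summer by 0.6 points, which scaled along the curve to 1.9 points, under the margin. I said neither, with Monday's slightly ahead. A second objection stayed open: the curve sends the whole charge to target, so I held 28.0% as a high figure.

The forecast gave 20% for Saturday's and 20.5% for Monday's, and neither, holding that “Saturday's and Monday's should come out nearly equal”.

The flasks gave 25.3% on Saturday's and 25.5% on Monday's, so the answer was neither.

    starting material → intermediate A (k = 1.80 × 10⁻⁵ s⁻¹)
    intermediate A ⇌ intermediate B (K = 0.670, k = 5.00 × 10⁻⁷ s⁻¹)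
    intermediate B ⇌ intermediate C (K = 1.20, k = 5.60 × 10⁻⁷ s⁻¹)
    intermediate A → target (k = 9.10 × 10⁻⁶ s⁻¹)
    target ⇌ isomer of the product (K = 0.380, k = 1.70 × 10⁻⁶ s⁻¹)
    starting material + protic impurity → quenched substrate (k = 2.70 × 10⁻⁴ M⁻¹ s⁻¹)

My lag curve stood 2.7 points above Saturday's target. On Saturday's target the time given weighed more than the passing of starting material and protic impurity into quenched substrate: Saturday's flask left ten times as long gives 57.5%, a gain of 32 points, and Saturday's run without that step gives 29.0%, a gain of 3.7 points. Read at 15 h on Monday's flask, the same lag constant of 24.0 h gives 13.0%, and that flask holds 13.1%.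

The runs are calculated for an exercise.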